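**The choice.** Thursday's may overshoot. If X is what is wanted, should its 20 min stay on the recipe or be cut?

| setting | elm | cedar | Thursday's | Monday's | Wednesday's |
|---|---|---|---|---|---|
| E | 0.20 M | 0.20 M | 0.20 M | 0.20 M | 0.20 M |
| D | 0.081 M | 0.65 M | 0.800 M | 0.200 M | 0.160 M |
| Z | 0.20 M | 0.20 M | 0.200 M | 0.200 M | 0.200 M |
| remark | run made earlier | run made earlier |  |  |  |
| time |  |  | 20 min | 20 min | 20 min |

| run | time / min | X / % | L / % | E / % |
|---|---|---|---|---|
| elm | 2.00 | 3.4 | 0.8 | 94.5 |
| elm | 5.00 | 10.8 | 0 | 90.6 |
| elm | 10.0 | 15.7 | 0.2 | 81.5 |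
| elm | 15.0 | 22.2 | 1.4 | 77.3 |
| elm | 20.0 | 24.0 | 0 | 75.7 |
| cedar | 1.50 | 22.5 | 1.0 | 72.7 |
| cedar | 3.00 | 40.6 | 1.0 | 55.4 |
| cedar | 6.00 | 59.1 | 0 | 34.7 |
| cedar | 10.0 | 66.8 | 0 | 21.5 |
| cedar | 20.0 | 68.9 | 0 | 3.6 |

(standard deviation of a reading: 1 percentage point)
- which of these holds the largest part of the E at the end of Thursday's (X / L / E / Q)
- which of these holds the largest part of the E at the end of Monday's (X / L / E / Q)
- which of these holds the largest part of the E at the end of Wednesday's (X / L / E / Q)
- X at the end of Thursday's, in percent of the E charged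
- steps under discussion: E + D -> Z + X; X + D -> Z + Q; Q + D -> Z + L; Z + L -> G

**Zero of scale.** Let e and x be the fractions of the E charge standing as E and X, and let s, the selectivity factor, be the rate constant of the second step over that of the first. Both steps take D, so x follows e: x is e to the power s, minus e, over one minus s. Equal steps would cap x at 36.8%, but the cedar run reads 68.9%, so the second step is slower.

**Reading s.** At 10.0 min the cedar run has lost 11.7% past X. For small s, that loss over ln(1/e) minus one plus e gives 0.156 as the reading of s, the second constant over the first. The top of x is then 71.0%, at e = 11.0%.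

**Reckoned.** Take mean D as the charge less half the E charge: 0.550 M for cedar, 0.700 M for Thursday's. Thursday's then gets 2.55 times cedar's exposure, so ln(1/e) is 3.91, e is 2.00% and x is 62.1%. That is past the top, and X still outweighs everything else together. For X, Thursday's should stop near 11.3 min.

At e = 0.5 the rule gives x = 47.1%, so the crossing lies just lower. Monday's, at equal charges, reaches e = 47.2% and x = 49.5%, a thin lead for X. Wednesday's has less D, so E is the choice there.

The forecast gave X, X, E and 63%, with the second constant “about one-sixth” of the first.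

**Next flask.** The flasks give X for Thursday's, X for Monday's and E for Wednesday's, with 62.0% of X in Thursday's.

    E + D → Z + X (k = 0.00520 L mol⁻¹ s⁻¹)
    X + D → Z + Q (k = 8.50 × 10⁻⁴ L mol⁻¹ s⁻¹)
    Q + D → Z + L (k = 0.00210 L mol⁻¹ s⁻¹)
    Z + L → G (k = 0.0780 L mol⁻¹ s⁻¹)

With the simulated e of 2.36%, the rule gives Thursday's x = 63.2%. Raising E to 0.50 M, all else as in Thursday's, leaves e = 9.24%, nearer the top, and the rule gives 70.8%. That flask holds 69.9% of X.

(The earlier runs and the new flask are simulated for an exercise; the scatter is artificial.)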